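**Plan**

1. Numbering runs from C1 (acyl carbon on the ring) to C18 (methyl); the target is 6Z,9R,10E,12Z,15Z. The retrosynthesis cuts, in this order, the four O–Si bonds of a persilylated precursor, C4–C5, C12=C13, C5–C6, C8–C9 and the aryl–C1 bond.
2. Feature used: C5 is the primary allylic carbon of the Z-C6=C7 olefin, and C4 ends the three-carbon tether from the C1 ketone, which sits between the two ortho oxygens of the phloroglucinol ring. Both carbons are electrophilic in their natural precursors (allylic chloride, γ-iodo ketone), so C4 is polarity-reversed as a ketone-tolerant alkylzinc and joined to C5 by cobalt-catalysed SN2 allyl–alkyl coupling with retention of the Z geometry.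
3. Forward: ring + C1–C4 from phloroglucinol (acylation, silylation, Cl/I exchange); C5–C18 from (E)-4,4-dimethoxybut-2-enal (C8–C9 propargylation, C5–C6 hydroxymethylation, semi-hydrogenation, acetal hydrolysis, C12=C13 Wittig, chlorination); then C4–C5 coupling and global desilylation. No ring is formed; the aromatic ring is bought.
4. Stereochemistry: C9 by catalyst-controlled asymmetric propargylation; Z-C6=C7 by Lindlar reduction; E-C10=C11 from the starting enal; Z-C12=C13 from the non-stabilised ylide; Z-C15=C16 from (Z)-hex-3-en-1-ol.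

Key step: step 13

(TBS = tert-butyldimethylsilyl throughout.)

**Route**

Step 1
Reactants: 1 phloroglucinol; 2 4-chlorobutanoyl chloride
Product: 3 4-chloro-1-(2,4,6-trihydroxyphenyl)butan-1-one
Conditions: AlCl3 (4 equiv), PhNO2/CH2Cl2, 0 to 40 °C; aq. HCl work-up
Reagents that add atoms: none
Why: Friedel–Crafts C-acylation of the very electron-rich ring should stop at the mono-ketone because the chelated 2,6-dihydroxyaryl ketone is deactivated, and the primary alkyl chloride is inert to AlCl3 at this temperature.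

Step 2
Reactants: 3 4-chloro-1-(2,4,6-trihydroxyphenyl)butan-1-one
Product: 4 4-chloro-1-[2,4,6-tris(tert-butyldimethylsilyloxy)phenyl]butan-1-one
Conditions: TBSCl (3.6 equiv), imidazole, DMAP (cat.), DMF, rt to 40 °C
Reagents that add atoms: tert-butyldimethylsilyl chloride, CC(C)(C)[Si](C)(C)Cl
Why: Silylation of the three phenols removes the acidic O–H groups that would quench the organozinc reagent and installs groups that fluoride can remove at the end without acid.

Step 3
Reactants: 4 4-chloro-1-[2,4,6-tris(tert-butyldimethylsilyloxy)phenyl]butan-1-one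
Product: 5 4-iodo-1-[2,4,6-tris(tert-butyldimethylsilyloxy)phenyl]butan-1-one
Conditions: NaI (5 equiv), acetone, reflux
Reagents that add atoms: sodium iodide, [Na+].[I-]
Why: Finkelstein halide exchange at the primary carbon, driven by precipitation of NaCl, should give the iodide needed for zinc insertion near room temperature.

Step 4
Reactants: 6 (Z)-hex-3-en-1-ol
Product: 7 (Z)-1-iodohex-3-ene
Conditions: I2, PPh3, imidazole, CH2Cl2, 0 °C to rt
Reagents that add atoms: iodine, II
Why: Appel-type iodination proceeds by SN2 displacement of the alkoxyphosphonium group at the primary carbon and leaves the remote Z olefin untouched.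

Step 5
Reactants: 7 (Z)-1-iodohex-3-ene
Product: 8 [(Z)-hex-3-enyl]triphenylphosphonium iodide
Conditions: PPh3, MeCN, reflux
Reagents that add atoms: triphenylphosphine, c1ccc(cc1)P(c1ccccc1)c1ccccc1
Why: SN2 quaternisation of triphenylphosphine by the primary iodide should give the Wittig salt that carries C13–C18 with the Z-C15=C16 olefin in place.

Step 6
Reactants: 9 (E)-4,4-dimethoxybut-2-enal; 10 allenylboronic acid pinacol ester
Product: 12 (4R,5E)-7,7-dimethoxyhept-5-en-1-yn-4-ol, via pinacol borate ester 11 (not isolated)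
Conditions: (R)-TRIP (5 mol%), 4 Å MS, toluene, −20 °C; aq. work-up
Reagents that add atoms: none
Why: Chiral phosphoric acid-catalysed asymmetric propargylation through a closed six-membered SE2' transition state, in which the (R)-catalyst (hydrogen-bonded to the boronate oxygen and the formyl hydrogen) is expected to direct the γ-carbon of the allenylboronate to the Re face of the aldehyde and so set C9 as R, while the acetal should survive the anhydrous, weakly acidic medium.

Step 7
Reactants: 12 (4R,5E)-7,7-dimethoxyhept-5-en-1-yn-4-ol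
Product: 13 (4R,5E)-4-(tert-butyldimethylsilyloxy)-7,7-dimethoxyhept-5-en-1-yne
Conditions: TBSCl, imidazole, DMF, rt
Reagents that add atoms: tert-butyldimethylsilyl chloride, CC(C)(C)[Si](C)(C)Cl
Why: Silylation of the secondary alcohol gives an ether that tolerates organolithium, ylide and organozinc reagents and is removed together with the aryl silyl ethers in the last step.

Step 8
Reactants: 13 (4R,5E)-4-(tert-butyldimethylsilyloxy)-7,7-dimethoxyhept-5-en-1-yne
Product: 15 (5R,6E)-5-(tert-butyldimethylsilyloxy)-8,8-dimethoxyoct-6-en-2-yn-1-ol, via lithium acetylide 14 (not isolated)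
Conditions: n-BuLi (1.05 equiv), THF, −78 °C; (CH2O)n, −78 °C to rt; H2O
Reagents that add atoms: paraformaldehyde (as formaldehyde), C=O
Why: Deprotonation of the terminal alkyne, the most acidic C–H, and 1,2-addition of the acetylide to formaldehyde should add C5 as a hydroxymethyl group without touching the acetal or the silyl ether.

Step 9
Reactants: 15 (5R,6E)-5-(tert-butyldimethylsilyloxy)-8,8-dimethoxyoct-6-en-2-yn-1-ol
Product: 16 (2Z,5R,6E)-5-(tert-butyldimethylsilyloxy)-8,8-dimethoxyocta-2,6-dien-1-ol
Conditions: H2 (1 atm), Lindlar catalyst, quinoline, EtOAc, rt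
Reagents that add atoms: none
Why: Lindlar semi-hydrogenation delivers both hydrogens syn from the poisoned palladium surface and so should give the Z-C6=C7 olefin, the isolated E olefin being reduced much more slowly.

Step 10
Reactants: 16 (2Z,5R,6E)-5-(tert-butyldimethylsilyloxy)-8,8-dimethoxyocta-2,6-dien-1-ol
Product: 17 (2E,4R,6Z)-4-(tert-butyldimethylsilyloxy)-8-hydroxyocta-2,6-dienal
Conditions: PPTS (cat.), acetone/H2O, rt to 40 °C
Reagents that add atoms: water, O
Why: Mild acid-catalysed hydrolysis of the allylic dimethyl acetal should free the conjugated aldehyde under conditions that leave the secondary silyl ether and the Z-allylic alcohol intact.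

Step 11
Reactants: 17 (2E,4R,6Z)-4-(tert-butyldimethylsilyloxy)-8-hydroxyocta-2,6-dienal; 8 [(Z)-hex-3-enyl]triphenylphosphonium iodide
Product: 19 (2Z,5R,6E,8Z,11Z)-5-(tert-butyldimethylsilyloxy)tetradeca-2,6,8,11-tetraen-1-ol, via phosphonium ylide 18 (not isolated)
Conditions: 8 (2.5 equiv), NaHMDS (2.4 equiv), THF, −78 °C; then 17, −78 to −20 °C
Reagents that add atoms: none
Why: Wittig olefination with a non-stabilised ylide under lithium-free conditions passes through the kinetically favoured cis-oxaphosphetane and should set Z-C12=C13 next to the existing E olefin, the excess ylide serving only to deprotonate the O–H group.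

Step 12
Reactants: 19 (2Z,5R,6E,8Z,11Z)-5-(tert-butyldimethylsilyloxy)tetradeca-2,6,8,11-tetraen-1-ol
Product: 21 (2Z,5R,6E,8Z,11Z)-1-chloro-5-(tert-butyldimethylsilyloxy)tetradeca-2,6,8,11-tetraene, via allylic mesylate 20 (not isolated)
Conditions: MsCl, 2,4,6-collidine, LiCl, DMF, 0 °C
Reagents that add atoms: lithium chloride, [Li+].[Cl-]
Why: Mesylation followed by SN2 chloride displacement at the primary allylic carbon should give the allylic chloride under non-ionising conditions, without allylic transposition or loss of the Z geometry.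

Step 13
Reactants: 5 4-iodo-1-[2,4,6-tris(tert-butyldimethylsilyloxy)phenyl]butan-1-one; 21 (2Z,5R,6E,8Z,11Z)-1-chloro-5-(tert-butyldimethylsilyloxy)tetradeca-2,6,8,11-tetraene
Product: 23 (6Z,9R,10E,12Z,15Z)-9-(tert-butyldimethylsilyloxy)-1-[2,4,6-tris(tert-butyldimethylsilyloxy)phenyl]octadeca-6,10,12,15-tetraen-1-one, via alkylzinc iodide 22 (not isolated)
Conditions: Zn dust (activated with BrCH2CH2Br/TMSCl), LiCl, THF, 30 °C; then 21, CoBr2 (10 mol%), THF/NMP, −10 °C to rt
Reagents that add atoms: none
Why: Zinc inserts into the primary C–I bond of 5 (LiCl-assisted) to give 22, a C4 nucleophile too weakly basic to enolise or attack the C1 ketone, which is also shielded by its two ortho silyloxy groups; C4, electrophilic in 5, is thereby polarity-reversed and united with C5, the electrophilic primary allylic carbon of 21. Cobalt(II) bromide is reduced and alkylated by 22, and the low-valent alkylcobalt species is believed to attack the allylic chloride at its unsubstituted terminus to give a σ-allyl(alkyl)cobalt intermediate that undergoes C(sp3)–C(sp3) reductive elimination faster than σ–π–σ equilibration. The closest known reaction type is the cobalt-catalysed allylation of functionalised alkylzinc reagents with primary allylic chlorides, which takes the SN2 course with retention of olefin geometry, in contrast to the SN2' course of copper-mediated allylation of zinc reagents. No ring is closed and no stereocentre is created; C9 is a spectator as its silyl ether. The step needs α over γ regioselectivity, retention of Z-C6=C7 and chemoselectivity over the ketone, the diene and the skipped olefins: the first two should follow from the σ-allyl pathway and from the contrast between the unhindered CH2Cl terminus and the secondary C7 flanked by the C9 silyloxy branch, the last from the mildness of the zinc reagent at −10 °C.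

Step 14
Reactants: 23 (6Z,9R,10E,12Z,15Z)-9-(tert-butyldimethylsilyloxy)-1-[2,4,6-tris(tert-butyldimethylsilyloxy)phenyl]octadeca-6,10,12,15-tetraen-1-one
Product: 24 (6Z,9R,10E,12Z,15Z)-9-hydroxy-1-(2,4,6-trihydroxyphenyl)octadeca-6,10,12,15-tetraen-1-one
Conditions: TBAF (5 equiv), AcOH (5 equiv), THF, 0 °C to rt; pH 6 buffer work-up under argon
Reagents that add atoms: none
Why: Fluoride-mediated desilylation, driven by Si–F bond formation, should cleave the three aryl silyl ethers and the secondary allylic silyl ether under buffered, non-acidic conditions that do not ionise the dienyl carbinol.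

**Compound list**

1 | phloroglucinol (benzene-1,3,5-triol) | Oc1cc(O)cc(O)c1 | starting material
2 | 4-chlorobutanoyl chloride | O=C(Cl)CCCCl | starting material
3 | 4-chloro-1-(2,4,6-trihydroxyphenyl)butan-1-one | O=C(CCCCl)c1c(O)cc(O)cc1O | intermediate
4 | 4-chloro-1-[2,4,6-tris(tert-butyldimethylsilyloxy)phenyl]butan-1-one | ClCCCC(=O)c1c(O[Si](C)(C)C(C)(C)C)cc(O[Si](C)(C)C(C)(C)C)cc1O[Si](C)(C)C(C)(C)C | intermediate
5 | 4-iodo-1-[2,4,6-tris(tert-butyldimethylsilyloxy)phenyl]butan-1-one | ICCCC(=O)c1c(O[Si](C)(C)C(C)(C)C)cc(O[Si](C)(C)C(C)(C)C)cc1O[Si](C)(C)C(C)(C)C | intermediate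
6 | (Z)-hex-3-en-1-ol | CC/C=C\CCO | starting material
7 | (Z)-1-iodohex-3-ene | CC/C=C\CCI | intermediate
8 | [(Z)-hex-3-enyl]triphenylphosphonium iodide | CC/C=C\CC[P+](c1ccccc1)(c1ccccc1)c1ccccc1.[I-] | intermediate
9 | (E)-4,4-dimethoxybut-2-enal (fumaraldehyde mono(dimethyl acetal)) | COC(OC)/C=C/C=O | starting material
10 | allenylboronic acid pinacol ester (4,4,5,5-tetramethyl-2-(propa-1,2-dienyl)-1,3,2-dioxaborolane) | C=C=CB1OC(C)(C)C(C)(C)O1 | starting material
11 | pinacol borate ester of 12 (O–B(pin) at C4) | COC(OC)/C=C/[C@H](OB1OC(C)(C)C(C)(C)O1)CC#C | intermediate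
12 | (4R,5E)-7,7-dimethoxyhept-5-en-1-yn-4-ol | COC(OC)/C=C/[C@H](O)CC#C | intermediate
13 | (4R,5E)-4-(tert-butyldimethylsilyloxy)-7,7-dimethoxyhept-5-en-1-yne | COC(OC)/C=C/[C@H](O[Si](C)(C)C(C)(C)C)CC#C | intermediate
14 | lithium acetylide of 13 | COC(OC)/C=C/[C@H](O[Si](C)(C)C(C)(C)C)CC#C[Li] | intermediate
15 | (5R,6E)-5-(tert-butyldimethylsilyloxy)-8,8-dimethoxyoct-6-en-2-yn-1-ol | COC(OC)/C=C/[C@H](O[Si](C)(C)C(C)(C)C)CC#CCO | intermediate
16 | (2Z,5R,6E)-5-(tert-butyldimethylsilyloxy)-8,8-dimethoxyocta-2,6-dien-1-ol | COC(OC)/C=C/[C@H](O[Si](C)(C)C(C)(C)C)C/C=C\CO | intermediate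
17 | (2E,4R,6Z)-4-(tert-butyldimethylsilyloxy)-8-hydroxyocta-2,6-dienal | O=C/C=C/[C@H](O[Si](C)(C)C(C)(C)C)C/C=C\CO | intermediate
18 | [(Z)-hex-3-enylidene]triphenylphosphorane | CC/C=C\CC=P(c1ccccc1)(c1ccccc1)c1ccccc1 | intermediate
19 | (2Z,5R,6E,8Z,11Z)-5-(tert-butyldimethylsilyloxy)tetradeca-2,6,8,11-tetraen-1-ol | CC/C=C\C/C=C\C=C\[C@H](O[Si](C)(C)C(C)(C)C)C/C=C\CO | intermediate
20 | methanesulfonate of 19 | CC/C=C\C/C=C\C=C\[C@H](O[Si](C)(C)C(C)(C)C)C/C=C\COS(C)(=O)=O | intermediate
21 | (2Z,5R,6E,8Z,11Z)-1-chloro-5-(tert-butyldimethylsilyloxy)tetradeca-2,6,8,11-tetraene | CC/C=C\C/C=C\C=C\[C@H](O[Si](C)(C)C(C)(C)C)C/C=C\CCl | intermediate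
22 | {4-oxo-4-[2,4,6-tris(tert-butyldimethylsilyloxy)phenyl]butyl}zinc iodide | I[Zn]CCCC(=O)c1c(O[Si](C)(C)C(C)(C)C)cc(O[Si](C)(C)C(C)(C)C)cc1O[Si](C)(C)C(C)(C)C | intermediate
23 | (6Z,9R,10E,12Z,15Z)-9-(tert-butyldimethylsilyloxy)-1-[2,4,6-tris(tert-butyldimethylsilyloxy)phenyl]octadeca-6,10,12,15-tetraen-1-one | CC/C=C\C/C=C\C=C\[C@H](O[Si](C)(C)C(C)(C)C)C/C=C\CCCCC(=O)c1c(O[Si](C)(C)C(C)(C)C)cc(O[Si](C)(C)C(C)(C)C)cc1O[Si](C)(C)C(C)(C)C | intermediate
24 | (6Z,9R,10E,12Z,15Z)-9-hydroxy-1-(2,4,6-trihydroxyphenyl)octadeca-6,10,12,15-tetraen-1-one | CC/C=C\C/C=C\C=C\[C@H](O)C/C=C\CCCCC(=O)c1c(O)cc(O)cc1O | target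

**Summary**

Total number of steps: 14. Longest linear sequence: 9 (steps 6 to 14).

**Steps most likely to fail**

Step 13. The risks are slow transfer of the alkyl group from the monoalkylzinc iodide to cobalt, leakage into SN2' attack at C7, Z-to-E isomerisation through a π-allyl intermediate, and reductive homocoupling of the allylic chloride. The fallback makes the C4–C5 bond at the alkyne oxidation level, before the polyene exists. Setting out from 15, bromination with CBr4/PPh3 in CH2Cl2 at 0 °C should give (5R,6E)-1-bromo-5-(tert-butyldimethylsilyloxy)-8,8-dimethoxyoct-6-en-2-yne F1. Negishi coupling of F1 with the zinc reagent 22 (from 5 as in step 13) under NiCl2·glyme/terpyridine in DMA at rt, the nickel-catalysed alkyl–propargyl coupling that gives alkynes and not allenes, should give (9R,10E)-9-(tert-butyldimethylsilyloxy)-12,12-dimethoxy-1-[2,4,6-tris(tert-butyldimethylsilyloxy)phenyl]dodec-10-en-6-yn-1-one F2. Lindlar semi-hydrogenation as in step 9 should give (6Z,9R,10E)-9-(tert-butyldimethylsilyloxy)-12,12-dimethoxy-1-[2,4,6-tris(tert-butyldimethylsilyloxy)phenyl]dodeca-6,10-dien-1-one F3. Acetal hydrolysis as in step 10 should give (2E,4R,6Z)-4-(tert-butyldimethylsilyloxy)-12-oxo-12-[2,4,6-tris(tert-butyldimethylsilyloxy)phenyl]dodeca-2,6-dienal F4. Wittig olefination of F4 with ylide 18 as in step 11, in which the C1 ketone is shielded by its two ortho silyloxy groups, should give 23, where the route is rejoined.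

Step 6. The risks are insufficient facial discrimination for the slim alkenyl aldehyde and loss of the dimethyl acetal under the acidic catalyst (if only the sense of induction proves opposite, (S)-TRIP is used). The fallback replaces asymmetric catalysis by resolution. Setting out from 9, Barbier propargylation with propargyl bromide and zinc in THF/aq. NH4Cl should give racemic (E)-7,7-dimethoxyhept-5-en-1-yn-4-ol F5. Lipase-catalysed transesterification (Burkholderia cepacia lipase, vinyl acetate, hexane, rt) is expected, by the usual empirical preference of lipases for secondary alcohols, to acylate the R enantiomer and give (4R,5E)-7,7-dimethoxyhept-5-en-1-yn-4-yl acetate F6 beside unreacted (4S,5E)-7,7-dimethoxyhept-5-en-1-yn-4-ol F7. After separation, methanolysis of F6 (K2CO3, MeOH, 0 °C) returns 12.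

Step 11. The risks are erosion of Z selectivity and base-induced γ-deprotonation or alkoxide side reactions of the hydroxy enal. The fallback builds C12=C13 through an alkyne. Setting out from 17, Ohira–Bestmann homologation (dimethyl (1-diazo-2-oxopropyl)phosphonate, K2CO3, MeOH, 0 °C) should give (2Z,5R,6E)-5-(tert-butyldimethylsilyloxy)nona-2,6-dien-8-yn-1-ol F8. Copper-mediated coupling of the terminal alkyne with (Z)-1-bromopent-2-ene (CuI, NaI, Cs2CO3, DMF, rt) should give (2Z,5R,6E,11Z)-5-(tert-butyldimethylsilyloxy)tetradeca-2,6,11-trien-8-yn-1-ol F9. cis-Reduction of the conjugated alkyne alone with Zn(Cu/Ag) in MeOH/H2O should give 19, where the route is rejoined.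

**Further compounds**

F1 | step 13 | (5R,6E)-1-bromo-5-(tert-butyldimethylsilyloxy)-8,8-dimethoxyoct-6-en-2-yne | COC(OC)/C=C/[C@H](O[Si](C)(C)C(C)(C)C)CC#CCBr
F2 | step 13 | (9R,10E)-9-(tert-butyldimethylsilyloxy)-12,12-dimethoxy-1-[2,4,6-tris(tert-butyldimethylsilyloxy)phenyl]dodec-10-en-6-yn-1-one | COC(OC)/C=C/[C@H](O[Si](C)(C)C(C)(C)C)CC#CCCCCC(=O)c1c(O[Si](C)(C)C(C)(C)C)cc(O[Si](C)(C)C(C)(C)C)cc1O[Si](C)(C)C(C)(C)C
F3 | step 13 | (6Z,9R,10E)-9-(tert-butyldimethylsilyloxy)-12,12-dimethoxy-1-[2,4,6-tris(tert-butyldimethylsilyloxy)phenyl]dodeca-6,10-dien-1-one | COC(OC)/C=C/[C@H](O[Si](C)(C)C(C)(C)C)C/C=C\CCCCC(=O)c1c(O[Si](C)(C)C(C)(C)C)cc(O[Si](C)(C)C(C)(C)C)cc1O[Si](C)(C)C(C)(C)C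
F4 | step 13 | (2E,4R,6Z)-4-(tert-butyldimethylsilyloxy)-12-oxo-12-[2,4,6-tris(tert-butyldimethylsilyloxy)phenyl]dodeca-2,6-dienal | O=C/C=C/[C@H](O[Si](C)(C)C(C)(C)C)C/C=C\CCCCC(=O)c1c(O[Si](C)(C)C(C)(C)C)cc(O[Si](C)(C)C(C)(C)C)cc1O[Si](C)(C)C(C)(C)C
F5 | step 6 | racemic (E)-7,7-dimethoxyhept-5-en-1-yn-4-ol | COC(OC)/C=C/C(O)CC#C
F6 | step 6 | (4R,5E)-7,7-dimethoxyhept-5-en-1-yn-4-yl acetate | COC(OC)/C=C/[C@H](OC(C)=O)CC#C
F7 | step 6 | (4S,5E)-7,7-dimethoxyhept-5-en-1-yn-4-ol | COC(OC)/C=C/[C@@H](O)CC#C
F8 | step 11 | (2Z,5R,6E)-5-(tert-butyldimethylsilyloxy)nona-2,6-dien-8-yn-1-ol | C#C/C=C/[C@H](O[Si](C)(C)C(C)(C)C)C/C=C\CO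
F9 | step 11 | (2Z,5R,6E,11Z)-5-(tert-butyldimethylsilyloxy)tetradeca-2,6,11-trien-8-yn-1-ol | CC/C=C\CC#C/C=C/[C@H](O[Si](C)(C)C(C)(C)C)C/C=C\CO
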